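The route rests on unzipping the oxirane-fused edge of the cyclohexenone. Ring atoms are labelled C1 (acetoxy carbinol), C2 (methyl-bearing alkene carbon), C3 (alkene CH), C4 (ketone), C5 (quaternary oxirane carbon with the chain), C6 (oxirane CH). The oxirane spans the C5–C6 ring bond and C5 lies next to the C4 carbonyl, i.e. an alpha,beta-epoxy (glycidic) ketone. An intramolecular Darzens reaction under chiral ion-pair catalysis exploits exactly this: it forges C5–C6 and C5–O in one operation, closes carbocycle and oxirane, and sets both stereocentres. Its precursor is an acyclic Z-enone bearing a racemic C5 bromide, a C6 aldehyde, a C1 dimethyl ketal and the silylated hydroxyfarnesyl chain.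

Key step: step 14

Notation: R = (2E,6E,10E)-12-(tert-butyldiphenylsilyloxy)-3,7,11-trimethyldodeca-2,6,10-trien-1-yl; PMB = 4-methoxybenzyl. The labels C1–C6 are also used for the acyclic compounds.

Design remarks:
- The chain hydroxyl travels as a TBDPS ether, because it must outlast the acidic unmasking of C1.
- C4 and C5 arrive together with the chain as one N-methoxy-N-methyl amide, so no enolate of the sensitive Z-enone has to be alkylated.
- The aldol half of the key step belongs to the enolendo class, because C4 and C5 both become ring members.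

Assumption: the sense of induction of the cinchona salt cannot be predicted for this substrate. The salt is used as the pseudoenantiomer, cinchonidine- or cinchonine-derived, that proves matched for (5R,6S).

Step 1
Reactants: 1 1,3-dihydroxyacetone (sold as its dimer)
Product: 2 2,2-dimethoxypropane-1,3-diol
Conditions: HC(OMe)3, MeOH, p-TsOH·H2O (cat.), rt
Reagents that add atoms: trimethyl orthoformate, COC(OC)OC; methanol, CO
Why: Acid-catalysed ketalisation, driven by the orthoester as water scavenger, turns the ketone into the dimethyl ketal that becomes C1; no stereocentre arises.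

Step 2
Reactants: 2 2,2-dimethoxypropane-1,3-diol
Product: 3 3-[(4-methoxybenzyl)oxy]-2,2-dimethoxypropan-1-ol
Conditions: NaH (1 equiv), 4-methoxybenzyl chloride, n-Bu4NI (cat.), THF/DMF, 0 °C to rt, 2 in excess
Reagents that add atoms: 4-methoxybenzyl chloride, COc1ccc(CCl)cc1
Why: Williamson etherification of the monosodium alkoxide of the cheap symmetrical diol distinguishes the two arms, the PMB-bearing one being the future C6.

Step 3
Reactants: 3 3-[(4-methoxybenzyl)oxy]-2,2-dimethoxypropan-1-ol
Product: 4 3-[(4-methoxybenzyl)oxy]-2,2-dimethoxypropanal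
Conditions: Dess–Martin periodinane, NaHCO3, CH2Cl2, 0 °C to rt
Reagents that add atoms: none
Why: Buffered Dess–Martin oxidation of a neopentyl-type primary alcohol stops at the non-enolisable aldehyde and spares ketal and PMB ether.

Step 4
Reactants: 4 3-[(4-methoxybenzyl)oxy]-2,2-dimethoxypropanal
Product: 5 1-{[(2,2-dimethoxybut-3-yn-1-yl)oxy]methyl}-4-methoxybenzene (alkynyl ketal HC≡C–C(OMe)2–CH2OPMB)
Conditions: dimethyl (1-diazo-2-oxopropyl)phosphonate, K2CO3, MeOH, 0 °C to rt
Reagents that add atoms: dimethyl (1-diazo-2-oxopropyl)phosphonate, CC(=O)C(=[N+]=[N-])P(=O)(OC)OC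
Why: Ohira–Bestmann (Seyferth–Gilbert) homologation converts the non-enolisable aldehyde into the terminal alkyne, the aldehyde carbon becoming C2 and the diazo carbon C3.

Step 5
Reactants: 6 (2E,6E)-farnesol
Product: 7 (2E,6E)-farnesyl bromide
Conditions: PBr3, Et2O, 0 °C
Reagents that add atoms: phosphorus tribromide, BrP(Br)Br
Why: Low-temperature SN2 bromination of the primary allylic alcohol through its phosphite ester keeps both E alkenes intact.

Step 6
Reactants: 8 N-methoxy-N-methylacetamide; 7 (2E,6E)-farnesyl bromide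
Product: 10 (4E,8E)-N-methoxy-N,5,9,13-tetramethyltetradeca-4,8,12-trienamide, via lithium enolate 9 (not isolated)
Conditions: 8 (excess), LiN(i-Pr)2 (LDA), THF, −78 °C; then 7, −78 to −20 °C
Reagents that add atoms: none
Why: Amide enolate alkylation, in which 9 displaces the primary allylic bromide by SN2 at the unsubstituted terminus, joins C5 to the chain and brings C4 along as an acyl donor.

Step 7
Reactants: 10 (4E,8E)-N-methoxy-N,5,9,13-tetramethyltetradeca-4,8,12-trienamide
Product: 11 (4E,8E,12E)-14-hydroxy-N-methoxy-N,5,9,13-tetramethyltetradeca-4,8,12-trienamide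
Conditions: SeO2 (cat.), t-BuOOH, salicylic acid (cat.), CH2Cl2, 0 °C to rt, partial conversion, 10 recycled
Reagents that add atoms: tert-butyl hydroperoxide, CC(C)(C)OO (oxygen atom, relayed by SeO2, O=[Se]=O)
Why: Catalytic SeO2 allylic hydroxylation (ene reaction, then [2,3]-sigmatropic shift) should pick the E-methyl group of the most accessible terminal isopropylidene unit, which fixes the 12E geometry, and partial conversion limits enal formation and attack on the inner alkenes.

Step 8
Reactants: 11 (4E,8E,12E)-14-hydroxy-N-methoxy-N,5,9,13-tetramethyltetradeca-4,8,12-trienamide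
Product: 12 (4E,8E,12E)-14-(tert-butyldiphenylsilyloxy)-N-methoxy-N,5,9,13-tetramethyltetradeca-4,8,12-trienamide (MeO(Me)N–C(=O)–CH2–R)
Conditions: t-BuPh2SiCl, imidazole, CH2Cl2, rt
Reagents that add atoms: tert-butylchlorodiphenylsilane, CC(C)(C)[Si](Cl)(c1ccccc1)c1ccccc1
Why: Imidazole-promoted silylation of the primary allylic alcohol installs a silyl ether robust enough for the bases ahead and for the acid of step 15.

Step 9
Reactants: 5 alkynyl ketal HC≡C–C(OMe)2–CH2OPMB; 12 amide MeO(Me)N–C(=O)–CH2–R
Product: 14 ynone PMBOCH2–C(OMe)2–C≡C–C(=O)–CH2–R, via lithium acetylide 13 (not isolated)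
Conditions: 5, n-BuLi, THF, −78 °C; then 12, −78 to 0 °C
Reagents that add atoms: none
Why: Weinreb ketone synthesis, in which 13 adds once to the N-methoxy-N-methyl amide without over-addition, forms the C3–C4 bond convergently.

Step 10
Reactants: 14 ynone PMBOCH2–C(OMe)2–C≡C–C(=O)–CH2–R
Product: 16 (Z)-enone PMBOCH2–C(OMe)2–C(Me)=CH–C(=O)–CH2–R (C1 cis to C4), via lithium allenolate 15 (not isolated)
Conditions: Me2CuLi (from CuI and MeLi), THF, −78 °C; AcOH/THF quench at −78 °C
Reagents that add atoms: lithium dimethylcuprate Me2CuLi, [Li+].C[Cu-]C (methyl group; prepared from methyllithium, [Li]C)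
Why: Gilman conjugate addition delivers methyl to C2, and 15 should be protonated at C3 in the plane of the C2 substituents from the side of the small methyl group, so C1 and C4 end up cis (Z), the same outcome as syn carbocupration followed by retentive protonolysis.

Step 11
Reactants: 16 (Z)-enone PMBOCH2–C(OMe)2–C(Me)=CH–C(=O)–CH2–R
Product: 18 racemic (Z)-bromo ketone PMBOCH2–C(OMe)2–C(Me)=CH–C(=O)–CHBr–R, via trimethylsilyl dienol ether 17 (not isolated)
Conditions: LiN(SiMe3)2, Me3SiCl, THF, −78 °C; then NBS, −78 °C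
Reagents that add atoms: N-bromosuccinimide, O=C1CCC(=O)N1Br; chlorotrimethylsilane, C[Si](C)(C)Cl (silyl group present in 17 only)
Why: Kinetic alpha-prime deprotonation with in situ silylation gives the cross-conjugated silyl dienol ether 17, which is far more nucleophilic than the trisubstituted alkenes, so electrophilic bromination occurs at C5, whose new stereocentre is racemic by design.

Step 12
Reactants: 18 racemic (Z)-bromo ketone PMBOCH2–C(OMe)2–C(Me)=CH–C(=O)–CHBr–R
Product: 19 racemic (Z)-bromo keto alcohol HOCH2–C(OMe)2–C(Me)=CH–C(=O)–CHBr–R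
Conditions: DDQ, CH2Cl2/pH 7 phosphate buffer, 0 °C
Reagents that add atoms: none
Why: Oxidative PMB cleavage (hydride abstraction from the electron-rich benzyl ether, then hydrolysis) runs under neutral conditions and is orthogonal to bromide, ketal, silyl ether and alkenes.

Step 13
Reactants: 19 racemic (Z)-bromo keto alcohol HOCH2–C(OMe)2–C(Me)=CH–C(=O)–CHBr–R
Product: 20 racemic (Z)-bromo keto aldehyde OHC–C(OMe)2–C(Me)=CH–C(=O)–CHBr–R
Conditions: Dess–Martin periodinane, NaHCO3, CH2Cl2, 0 °C; used after short filtration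
Reagents that add atoms: none
Why: Dess–Martin oxidation under NaHCO3 buffer is too weakly basic to touch the acidic C5–H or the Z-enone, and it drains the open hydroxy ketone form even if 19 rests partly as its cyclic C4 hemiketal tautomer.

Step 14
Reactants: 20 racemic (Z)-bromo keto aldehyde OHC–C(OMe)2–C(Me)=CH–C(=O)–CHBr–R
Product: 23 (5R,6S)-epoxyquinone C1 dimethyl monoketal with R on C5, via bromo enolate 21 (not isolated), via trans-bromohydrin aldolate 22 (not isolated)
Conditions: N-[4-(trifluoromethyl)benzyl]cinchonidinium or -cinchoninium bromide (10 mol %; the pseudoenantiomer that gives (5R,6S)-23), LiOH·H2O (solid), n-Bu2O, 0.01 M, 0 °C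
Reagents that add atoms: none
Why: Proposed new method: the hydroxide ion pair of the chiral ammonium cation removes the only acidic proton, C5–H between C4=O and Br, so the configuration of the racemic bromide is erased in enolate 21, C5 adds to the C6 aldehyde, and aldolate 22 expels bromide by rear-side attack of its oxygen on C5. The closest known reaction types are base-mediated intramolecular Darzens condensations and intermolecular phase-transfer-catalysed asymmetric Darzens reactions of alpha-halo ketones with aldehydes; a catalytic enantioselective ring-closing version on a bromo keto aldehyde has not been shown. The carbocycle closes 6-(enolendo)-exo-trig, since both enolate carbons C4 and C5 end up in the new ring, and the oxirane closes 3-exo-tet. C5 and C6 are tied to each other by the substrate: only the aldolate with oxygen and bromine antiperiplanar can close, the other diastereomer reverts by retro-aldol, and a three-membered ring can only be cis-fused to the six-membered one. The absolute sense (5R,6S) is controlled by the catalyst alone, whose cation (with its free C9 hydroxyl as hydrogen-bond donor) must favour one of the two mirror-image addition–displacement channels, so enantioface selectivity at the enolate is the selectivity the step needs. The substrate secures the rest: the Z-alkene keeps C5 and C6 within reach, the fully substituted C1 ketal makes the aldehyde non-enolisable and leaves no acidic C1–H, the vinylic C3 rules out a Favorskii pathway, and dilution suppresses intermolecular aldol addition.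

Step 15
Reactants: 23 (5R,6S)-epoxyquinone C1 dimethyl monoketal with R on C5
Product: 24 (5R,6S)-5,6-epoxy-2-methyl-5-R-cyclohex-2-ene-1,4-dione (epoxyquinone)
Conditions: p-TsOH·H2O (cat.), acetone/H2O, rt
Reagents that add atoms: water, O
Why: Acid-catalysed ketal hydrolysis unmasks C1, while the oxirane, deactivated towards acid by its carbonyl neighbours, the TBDPS ether and the C5 and C6 stereocentres should stay untouched.

Step 16
Reactants: 24 (5R,6S)-epoxyquinone
Product: 25 (1R,5R,6R)-epoxyquinol (C1 hydroxyl syn to the oxirane oxygen, C4 ketone retained, R on C5)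
Conditions: NaBH4 (0.5 equiv), CeCl3·7H2O, MeOH/THF, −78 °C
Reagents that add atoms: none
Why: In this Luche 1,2-reduction C4 is screened on one face by the oxirane oxygen and on the other by the chain on the adjacent quaternary C5, and it is deactivated by the vinylogous C2 methyl donor, so hydride should enter at C1 from the face anti to the oxirane and set 1R.

Step 17
Reactants: 25 (1R,5R,6R)-epoxyquinol
Product: 26 (1R,5R,6R)-epoxyquinol acetate (O-TBDPS yanuthone L)
Conditions: Ac2O, pyridine, 4-(dimethylamino)pyridine (cat.), CH2Cl2, 0 °C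
Reagents that add atoms: acetic anhydride, CC(=O)OC(C)=O
Why: Nucleophile-catalysed O-acylation of the only free hydroxyl proceeds with retention at C1.

Step 18
Reactants: 26 (1R,5R,6R)-epoxyquinol acetate (O-TBDPS yanuthone L)
Product: 27 yanuthone L, (1R,5R,6R)
Conditions: HF·pyridine, pyridine, THF, 0 °C to rt
Reagents that add atoms: none
Why: Fluoride-driven desilylation in a buffered, weakly acidic medium frees the primary allylic alcohol without touching acetate, oxirane or enone.

Compound list
1 | 1,3-dihydroxyacetone | OCC(=O)CO | starting material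
2 | 2,2-dimethoxypropane-1,3-diol | COC(CO)(CO)OC | intermediate
3 | 3-[(4-methoxybenzyl)oxy]-2,2-dimethoxypropan-1-ol | COc1ccc(COCC(CO)(OC)OC)cc1 | intermediate
4 | 3-[(4-methoxybenzyl)oxy]-2,2-dimethoxypropanal | COc1ccc(COCC(C=O)(OC)OC)cc1 | intermediate
5 | alkynyl ketal HC≡C–C(OMe)2–CH2OPMB | COc1ccc(COCC(OC)(OC)C#C)cc1 | intermediate
6 | (2E,6E)-farnesol | CC(C)=CCC/C(C)=C/CC/C(C)=C/CO | starting material
7 | (2E,6E)-farnesyl bromide | CC(C)=CCC/C(C)=C/CC/C(C)=C/CBr | intermediate
8 | N-methoxy-N-methylacetamide | CC(=O)N(C)OC | starting material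
9 | lithium enolate of 8 | [Li+].C=C([O-])N(C)OC | intermediate (not isolated)
10 | (4E,8E)-N-methoxy-N,5,9,13-tetramethyltetradeca-4,8,12-trienamide | CC(C)=CCC/C(C)=C/CC/C(C)=C/CCC(=O)N(C)OC | intermediate
11 | (4E,8E,12E)-14-hydroxy analogue of 10 | OC/C(C)=C/CC/C(C)=C/CC/C(C)=C/CCC(=O)N(C)OC | intermediate
12 | TBDPS ether of 11, MeO(Me)N–C(=O)–CH2–R | CC(C)(C)[Si](c1ccccc1)(c1ccccc1)OC/C(C)=C/CC/C(C)=C/CC/C(C)=C/CCC(=O)N(C)OC | intermediate
13 | lithium acetylide of 5 | [Li+].[C-]#CC(OC)(OC)COCc1ccc(OC)cc1 | intermediate (not isolated)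
14 | ynone PMBOCH2–C(OMe)2–C≡C–C(=O)–CH2–R | COc1ccc(COCC(OC)(OC)C#CC(=O)CC/C=C(\C)CC/C=C(\C)CC/C=C(\C)CO[Si](c2ccccc2)(c2ccccc2)C(C)(C)C)cc1 | intermediate
15 | lithium allenolate from methyl addition to C2 of 14 | [Li+].COc1ccc(COCC(OC)(OC)C(C)=C=C([O-])CC/C=C(\C)CC/C=C(\C)CC/C=C(\C)CO[Si](c2ccccc2)(c2ccccc2)C(C)(C)C)cc1 | intermediate (not isolated)
16 | (Z)-enone PMBOCH2–C(OMe)2–C(Me)=CH–C(=O)–CH2–R | COc1ccc(COCC(OC)(OC)/C(C)=C\C(=O)CC/C=C(\C)CC/C=C(\C)CC/C=C(\C)CO[Si](c2ccccc2)(c2ccccc2)C(C)(C)C)cc1 | intermediate
17 | C4 trimethylsilyl dienol ether of 16 (C4=C5 geometry immaterial) | COc1ccc(COCC(OC)(OC)/C(C)=C\C(O[Si](C)(C)C)=CC/C=C(\C)CC/C=C(\C)CC/C=C(\C)CO[Si](c2ccccc2)(c2ccccc2)C(C)(C)C)cc1 | intermediate (not isolated)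
18 | (Z)-bromo ketone, PMB ether, racemic at C5 | COc1ccc(COCC(OC)(OC)/C(C)=C\C(=O)C(Br)C/C=C(\C)CC/C=C(\C)CC/C=C(\C)CO[Si](c2ccccc2)(c2ccccc2)C(C)(C)C)cc1 | intermediate
19 | (Z)-bromo keto alcohol, racemic at C5 | OCC(OC)(OC)/C(C)=C\C(=O)C(Br)C/C=C(\C)CC/C=C(\C)CC/C=C(\C)CO[Si](c1ccccc1)(c1ccccc1)C(C)(C)C | intermediate
20 | (Z)-bromo keto aldehyde, racemic at C5 (key-step precursor) | O=CC(OC)(OC)/C(C)=C\C(=O)C(Br)C/C=C(\C)CC/C=C(\C)CC/C=C(\C)CO[Si](c1ccccc1)(c1ccccc1)C(C)(C)C | intermediate
21 | C4–C5 bromo enolate of 20 (chiral ammonium counter-ion omitted) | O=CC(OC)(OC)/C(C)=C\C([O-])=C(Br)C/C=C(\C)CC/C=C(\C)CC/C=C(\C)CO[Si](c1ccccc1)(c1ccccc1)C(C)(C)C | intermediate (not isolated)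
22 | (5S,6R)-trans-bromohydrin aldolate (counter-ion omitted) | COC1(OC)C(C)=CC(=O)[C@](Br)(C/C=C(\C)CC/C=C(\C)CC/C=C(\C)CO[Si](c2ccccc2)(c2ccccc2)C(C)(C)C)[C@@H]1[O-] | intermediate (not isolated)
23 | (5R,6S)-epoxyquinone C1 dimethyl monoketal (key-step product) | COC1(OC)C(C)=CC(=O)[C@]2(C/C=C(\C)CC/C=C(\C)CC/C=C(\C)CO[Si](c3ccccc3)(c3ccccc3)C(C)(C)C)O[C@H]12 | intermediate
24 | (5R,6S)-epoxyquinone | O=C1C(C)=CC(=O)[C@]2(C/C=C(\C)CC/C=C(\C)CC/C=C(\C)CO[Si](c3ccccc3)(c3ccccc3)C(C)(C)C)O[C@H]12 | intermediate
25 | (1R,5R,6R)-epoxyquinol | O[C@@H]1C(C)=CC(=O)[C@]2(C/C=C(\C)CC/C=C(\C)CC/C=C(\C)CO[Si](c3ccccc3)(c3ccccc3)C(C)(C)C)O[C@H]12 | intermediate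
26 | (1R,5R,6R)-epoxyquinol acetate, TBDPS ether | CC(=O)O[C@@H]1C(C)=CC(=O)[C@]2(C/C=C(\C)CC/C=C(\C)CC/C=C(\C)CO[Si](c3ccccc3)(c3ccccc3)C(C)(C)C)O[C@H]12 | intermediate
27 | yanuthone L | CC(=O)O[C@@H]1C(C)=CC(=O)[C@]2(C/C=C(\C)CC/C=C(\C)CC/C=C(\C)CO)O[C@H]12 | target

Total step count: 18. Longest linear sequence: 14 (steps 5–8, then 9–18; the branch through steps 1–4 has the same length).

Steps most likely to fail

1. Step 14 (new method).
What may go wrong:
- weak discrimination between the mirror-image addition–displacement channels;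
- uncatalysed closure at the surface of the solid base;
- E2 loss of HBr towards the chain;
- hydroxide attack on the aldehyde with loss of formate;
- Z-to-E isomerisation of the enone.

The fallback uses only known reaction types and separates ring closure from oxygen transfer. It sets out from 16 and comes back at 23. Bromination is omitted. DDQ in CH2Cl2/pH 7 buffer frees the C6 hydroxyl of 16 to give hydroxy enone F1, and Dess–Martin oxidation gives keto aldehyde F2. DBU in toluene then brings about an intramolecular aldol condensation (C5 onto C6, then E1cB loss of water) to quinone monoketal F3, a 4,4-dimethoxycyclohexa-2,5-dienone. A Weitz–Scheffer epoxidation under chiral phase-transfer catalysis follows (t-BuOOH, aqueous NaOH, N-benzylcinchonidinium or -cinchoninium chloride as the pseudoenantiomer that gives the drawn configuration, toluene). It should attack C6, the beta-carbon that carries no methyl group, and close onto C5 to give 23.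

2. Step 16.
What may go wrong:
- hydride entering C1 from the oxirane face;
- competing attack at C4;
- conjugate reduction of the enedione.

The fallback fixes C1 by substitution instead of by hydride trajectory. It sets out from 24 and comes back at 26. The reduction is run as before and the C1 epimers are separated. The (1S)-epoxyquinol F4 (hydroxyl anti to the oxirane) is esterified under Mitsunobu conditions (AcOH, PPh3, diisopropyl azodicarboxylate, THF, 0 °C). SN2 inversion at C1 leads directly to 26, and any 25 is acetylated as in step 17, so both epimers converge.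

3. Step 10.
What may go wrong:
- erosion of the Z geometry by equilibration of the copper-bound adduct;
- isomerisation of the crowded Z-enone during quench and chromatography; the E isomer cannot cyclise in step 14.

The fallback moves the methyl transfer to the alcohol oxidation level, where the alkenyl metal is configurationally stable. It sets out from 14 and comes back at 16. Luche reduction (NaBH4, CeCl3·7H2O, MeOH, −78 °C) gives racemic propargylic alcohol F5. Alkoxide-directed syn carbomagnesiation (MeMgBr in excess, Fe(acac)3 cat., THF, −78 to 0 °C) places methyl on the distal carbon C2 and magnesium on C3. Retentive protonolysis gives (Z)-allylic alcohol F6, and MnO2 in CH2Cl2 oxidises it to 16.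

Further compounds
F1 | step 14 | (Z)-hydroxy enone HOCH2–C(OMe)2–C(Me)=CH–C(=O)–CH2–R | OCC(OC)(OC)/C(C)=C\C(=O)CC/C=C(\C)CC/C=C(\C)CC/C=C(\C)CO[Si](c1ccccc1)(c1ccccc1)C(C)(C)C
F2 | step 14 | (Z)-keto aldehyde OHC–C(OMe)2–C(Me)=CH–C(=O)–CH2–R | O=CC(OC)(OC)/C(C)=C\C(=O)CC/C=C(\C)CC/C=C(\C)CC/C=C(\C)CO[Si](c1ccccc1)(c1ccccc1)C(C)(C)C
F3 | step 14 | quinone monoketal, 4,4-dimethoxy-5-methyl-2-R-cyclohexa-2,5-dienone | COC1(OC)C=C(C/C=C(\C)CC/C=C(\C)CC/C=C(\C)CO[Si](c2ccccc2)(c2ccccc2)C(C)(C)C)C(=O)C=C1C
F4 | step 16 | (1S,5R,6R)-epoxyquinol, C1 epimer of 25 | O[C@H]1C(C)=CC(=O)[C@]2(C/C=C(\C)CC/C=C(\C)CC/C=C(\C)CO[Si](c3ccccc3)(c3ccccc3)C(C)(C)C)O[C@H]12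
F5 | step 10 | racemic propargylic alcohol PMBOCH2–C(OMe)2–C≡C–CH(OH)–CH2–R | COc1ccc(COCC(OC)(OC)C#CC(O)CC/C=C(\C)CC/C=C(\C)CC/C=C(\C)CO[Si](c2ccccc2)(c2ccccc2)C(C)(C)C)cc1
F6 | step 10 | racemic (Z)-allylic alcohol PMBOCH2–C(OMe)2–C(Me)=CH–CH(OH)–CH2–R | COc1ccc(COCC(OC)(OC)/C(C)=C\C(O)CC/C=C(\C)CC/C=C(\C)CC/C=C(\C)CO[Si](c2ccccc2)(c2ccccc2)C(C)(C)C)cc1
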